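**Plan**
- Retrosynthetic cuts, in order: the two C5–prenyl bonds (back to an aromatic acylphloroglucinol); the two C–CH3 bonds of the carbinol (back to a C2 methyl ester); O1–C2 and C2–C3 together (dihydrofuran opened to an ortho-quinone methide plus a one-carbon ylide); then C3–C3a, the two benzyl ethers and the aryl–acyl bond, down to phloroglucinol.
- Enabling feature (benzofuran numbering O1, C2, C3, C3a, C4–C7, C7a): in the five-membered ring, C2 is the only atom bonded to both O1 and C3, so it can be delivered as a single ylide carbon bridging the two ends of the heterodiene O1=C7a–C3a=C3.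
- Forward order: the carbocycle is the phloroglucinol ring from the start; acylation, bis-benzylation and sulfonylmethylation beside the chelated phenol arm it; the (4+1) annulation closes the dihydrofuran, the only ring made; hydrogenolysis, methyl Grignard addition and dearomative gem-diprenylation at C5 finish the molecule.
- Stereochemistry: C2 (R), the only stereocentre, is set in the annulation by an O-methylquinine or O-methylquinidine leaving group on the ammonium ylide and is not touched afterwards.

Key step: step 5

Remark 1: the target is an enolised β-triketone whose tautomers interconvert; it is written throughout as the exocyclic enol of the given structure, with the enol OH on the side of the C6 carbonyl.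
Remark 2: the cinchona alkaloid is defined as the pseudo-enantiomer whose ammonium group gives the (R) sense at C2; the choice changes nothing else in steps 4 and 5.

**Step 1**
Reactants: 1 phloroglucinol; 2 isobutyryl chloride
Product: 3 2-methyl-1-(2,4,6-trihydroxyphenyl)propan-1-one
Conditions: AlCl3 (3.5 equiv), PhNO2, 65 °C; then ice/aq. HCl
Reagents that add atoms: isobutyryl chloride 2, CC(C)C(=O)Cl
Why: Friedel–Crafts C-acylation of the strongly activated triol should stop after one acyl group because the product ketone, chelated by its ortho hydroxyls and complexed to AlCl3, is deactivated towards a second acylation.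

**Step 2**
Reactants: 3 2-methyl-1-(2,4,6-trihydroxyphenyl)propan-1-one
Product: 5 1-[2,4-bis(benzyloxy)-6-hydroxyphenyl]-2-methylpropan-1-one, via mono-benzyl ether 4 (not isolated)
Conditions: BnBr (2.1 equiv), K2CO3 (2.2 equiv), DMF, 0 °C to rt
Reagents that add atoms: benzyl bromide, BrCc1ccccc1
Why: Williamson etherification should take the most acidic para hydroxyl first (4) and then one of the two ortho hydroxyls, the last one staying free because it is locked in a hydrogen bond to the ketone, and benzyl ethers are chosen because they survive the formic acid of step 3 and leave under neutral conditions in step 6.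

**Step 3**
Reactants: 5 1-[2,4-bis(benzyloxy)-6-hydroxyphenyl]-2-methylpropan-1-one
Product: 7 1-[4,6-bis(benzyloxy)-2-hydroxy-3-{[(4-methylphenyl)sulfonyl]methyl}phenyl]-2-methylpropan-1-one, via hydroxymethyl phenol 6 (not isolated)
Conditions: 37% aq. HCHO (1.2 equiv), p-TolSO2Na (2 equiv), HCO2H–THF 1:1, 40 °C
Reagents that add atoms: formaldehyde, C=O; sodium 4-methylbenzenesulfinate, [Na+].[O-]S(=O)c1ccc(C)cc1
Why: Mannich-type three-component sulfonylmethylation, in which acid-promoted hydroxymethylation gives 6, whose benzylic cation (a protonated ortho-quinone methide) is trapped at sulfur by the sulfinate; the carbon between OH and OBn should be preferred over the more crowded one between two OBn groups, and excess sulfinate should outcompete a second arene for the cation.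

**Step 4**
Reactants: 8 quinine or quinidine
Product: 9 O-methylquinine or O-methylquinidine (methyl ether at the carbinol oxygen)
Conditions: NaH (1.2 equiv), DMF, 0 °C to rt; then MeI (1.05 equiv), 0 °C
Reagents that add atoms: iodomethane, CI
Why: Williamson ether synthesis in which the sodium alkoxide is far more nucleophilic than the quinuclidine nitrogen towards one equivalent of MeI, the usual way to O-alkyl cinchona alkaloids, with no stereocentre touched.

**Step 5**
Reactants: 7 1-[4,6-bis(benzyloxy)-2-hydroxy-3-{[(4-methylphenyl)sulfonyl]methyl}phenyl]-2-methylpropan-1-one; 9 O-methylquinine or O-methylquinidine (the pseudo-enantiomer that delivers the 2R ester); 10 methyl bromoacetate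
Product: 14 methyl (2R)-4,6-bis(benzyloxy)-7-(2-methylpropanoyl)-2,3-dihydro-1-benzofuran-2-carboxylate, via ammonium bromide 11 (not isolated), via ortho-quinone methide 12 (not isolated), via phenoxide betaine 13 (not isolated)
Conditions: 9 and 10 (1.5 equiv each), CH2Cl2, rt; then 7, Cs2CO3 (3.5 equiv), −20 °C to rt
Reagents that add atoms: methyl bromoacetate 10, COC(=O)CBr
Why: The quinuclidine nitrogen of 9 is alkylated by 10 to give 11, and Cs2CO3 then converts 11 into the ester-stabilised ammonium ylide and deprotonates the chelated phenol of 7, which expels p-toluenesulfinate by 1,4-elimination to release 12; the ylide carbon adds to the exocyclic methylene of 12 (C2–C3 bond), the ring re-aromatises to betaine 13, and O1 then displaces the amine (O1–C2 bond). The closest known reaction type is the formal (4+1) annulation of cinchona-derived ammonium ylides, and of sulfonium ylides, with ortho-quinone methides generated in situ from 2-(sulfonylmethyl)phenols. The dihydrofuran ring closes by a 5-exo-tet intramolecular SN2 substitution at the carbon alpha to the ester, with inversion and release of 9, which can be recovered. The new stereocentre C2 is controlled by the cinchona ammonium group alone: it shields one face of the ylide carbon during C–C bond formation and, because the ammonium-bearing carbon of 13 stays acidic and can epimerise before ring closure (Curtin–Hammett situation), it also decides which epimer closes, the (S)-betaine giving the (R)-ester. The step needs enantioselection with no C3 substituent to reinforce it, the least explored case, which rests on the chiral leaving group and on low temperature to keep the product ester from enolising; it also needs O1 to end up at C7a next to the acyl-bearing C7, which is secured because the only free phenol of 7 is the chelated one ortho to the sulfonylmethyl group, while complete quaternisation before base is added removes free bromoacetate and so prevents O-alkylation of the phenoxide.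

**Step 6**
Reactants: 14 methyl (2R)-4,6-bis(benzyloxy)-7-(2-methylpropanoyl)-2,3-dihydro-1-benzofuran-2-carboxylate
Product: 15 methyl (2R)-4,6-dihydroxy-7-(2-methylpropanoyl)-2,3-dihydro-1-benzofuran-2-carboxylate
Conditions: H2 (1 atm), 10% Pd/C, EtOAc–MeOH, rt
Reagents that add atoms: none
Why: Catalytic hydrogenolysis should cleave only the two benzyl aryl ethers, since the C2–O1 bond is not benzylic at carbon, the chelated aryl ketone and the ester are not reduced under neutral conditions, and the C2 stereocentre is not involved.

**Step 7**
Reactants: 15 methyl (2R)-4,6-dihydroxy-7-(2-methylpropanoyl)-2,3-dihydro-1-benzofuran-2-carboxylate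
Product: 17 1-[(2R)-4,6-dihydroxy-2-(2-hydroxypropan-2-yl)-2,3-dihydro-1-benzofuran-7-yl]-2-methylpropan-1-one, via methyl ketone 16 (not isolated)
Conditions: MeMgBr (6 equiv), THF, −20 °C to rt; then aq. NH4Cl
Reagents that add atoms: methylmagnesium bromide, C[Mg]Br
Why: Double Grignard addition to the alpha-alkoxy ester through 16, in which the first two equivalents turn the phenols into magnesium phenoxides so that the C7 ketone becomes part of an electron-rich vinylogous carboxylate flanked by isopropyl and two ortho substituents and should not be attacked, while addition to the ester and to 16 should outrun enolisation so that the C2 configuration is kept.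

**Step 8**
Reactants: 17 1-[(2R)-4,6-dihydroxy-2-(2-hydroxypropan-2-yl)-2,3-dihydro-1-benzofuran-7-yl]-2-methylpropan-1-one; 18 prenyl bromide
Product: 20 garcinielliptone HC (5,5-diprenyl enolised triketone of the target structure), via 5-prenyl phenol 19 (not isolated)
Conditions: NaOMe (3 equiv), MeOH, 0 °C; 18 (2.5–3 equiv), 0 °C to rt; then aq. citric acid
Reagents that add atoms: prenyl bromide 18, CC(C)=CCBr
Why: Base-mediated dearomative gem-dialkylation of an acylphloroglucinol, the classical entry to lupulone-type triketones, in which the phenoxide dianion is C-alkylated at C5, the only unsubstituted ring carbon and ortho to both oxygens, to give 19, and a second alkylation at the same carbon breaks aromaticity to the enolised β-triketone, with methanol hydrogen-bonding the oxygens in favour of C- over O-alkylation and the distant C2 stereocentre untouched.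

**Compound list**
1 | phloroglucinol (benzene-1,3,5-triol) | Oc1cc(O)cc(O)c1 | starting material
2 | isobutyryl chloride (2-methylpropanoyl chloride) | CC(C)C(=O)Cl | starting material
3 | 2-methyl-1-(2,4,6-trihydroxyphenyl)propan-1-one | CC(C)C(=O)c1c(O)cc(O)cc1O | intermediate
4 | 1-[4-(benzyloxy)-2,6-dihydroxyphenyl]-2-methylpropan-1-one; formed in the flask, not isolated | CC(C)C(=O)c1c(O)cc(OCc2ccccc2)cc1O | intermediate
5 | 1-[2,4-bis(benzyloxy)-6-hydroxyphenyl]-2-methylpropan-1-one | CC(C)C(=O)c1c(O)cc(OCc2ccccc2)cc1OCc1ccccc1 | intermediate
6 | 1-[4,6-bis(benzyloxy)-2-hydroxy-3-(hydroxymethyl)phenyl]-2-methylpropan-1-one; formed in the flask, not isolated | CC(C)C(=O)c1c(O)c(CO)c(OCc2ccccc2)cc1OCc1ccccc1 | intermediate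
7 | 1-[4,6-bis(benzyloxy)-2-hydroxy-3-{[(4-methylphenyl)sulfonyl]methyl}phenyl]-2-methylpropan-1-one | CC(C)C(=O)c1c(O)c(CS(=O)(=O)c2ccc(C)cc2)c(OCc2ccccc2)cc1OCc1ccccc1 | intermediate
8 | quinine or quinidine; the structures of 8, 9, 11 and 13 do not show the hand of the alkaloid | COc1ccc2nccc(C(C3CC4CCN3CC4C=C)O)c2c1 | starting material
9 | O-methylquinine or O-methylquinidine | COc1ccc2nccc(C(C3CC4CCN3CC4C=C)OC)c2c1 | intermediate
10 | methyl bromoacetate | COC(=O)CBr | starting material
11 | N-(2-methoxy-2-oxoethyl)-O-methylquininium or -quinidinium bromide, alkylated at the quinuclidine nitrogen; formed in the flask, not isolated | COc1ccc2nccc(C(C3CC4CC[N+]3(CC(=O)OC)CC4C=C)OC)c2c1.[Br-] | intermediate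
12 | 3,5-bis(benzyloxy)-6-methylidene-2-(2-methylpropanoyl)cyclohexa-2,4-dien-1-one; formed in the flask, not isolated | CC(C)C(=O)C1=C(OCc2ccccc2)C=C(OCc2ccccc2)C(=C)C1=O | intermediate
13 | 3,5-bis(benzyloxy)-2-[(2S)-3-methoxy-3-oxo-2-(O-methylquininium-N-yl or O-methylquinidinium-N-yl)propyl]-6-(2-methylpropanoyl)phenolate, the productive betaine epimer; formed in the flask, not isolated | COc1ccc2nccc(C(C3CC4CC[N+]3([C@@H](Cc5c([O-])c(C(=O)C(C)C)c(OCc6ccccc6)cc5OCc5ccccc5)C(=O)OC)CC4C=C)OC)c2c1 | intermediate
14 | methyl (2R)-4,6-bis(benzyloxy)-7-(2-methylpropanoyl)-2,3-dihydro-1-benzofuran-2-carboxylate | CC(C)C(=O)c1c(OCc2ccccc2)cc(OCc2ccccc2)c2c1O[C@@H](C(=O)OC)C2 | intermediate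
15 | methyl (2R)-4,6-dihydroxy-7-(2-methylpropanoyl)-2,3-dihydro-1-benzofuran-2-carboxylate | CC(C)C(=O)c1c(O)cc(O)c2c1O[C@@H](C(=O)OC)C2 | intermediate
16 | 1-[(2R)-2-acetyl-4,6-dihydroxy-2,3-dihydro-1-benzofuran-7-yl]-2-methylpropan-1-one; formed in the flask, not isolated | CC(C)C(=O)c1c(O)cc(O)c2c1O[C@@H](C(C)=O)C2 | intermediate
17 | 1-[(2R)-4,6-dihydroxy-2-(2-hydroxypropan-2-yl)-2,3-dihydro-1-benzofuran-7-yl]-2-methylpropan-1-one | CC(C)C(=O)c1c(O)cc(O)c2c1O[C@@H](C(C)(C)O)C2 | intermediate
18 | prenyl bromide (1-bromo-3-methylbut-2-ene) | CC(C)=CCBr | starting material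
19 | 1-[(2R)-4,6-dihydroxy-2-(2-hydroxypropan-2-yl)-5-(3-methylbut-2-en-1-yl)-2,3-dihydro-1-benzofuran-7-yl]-2-methylpropan-1-one; formed in the flask, not isolated | CC(C)C(=O)c1c(O)c(CC=C(C)C)c(O)c2c1O[C@@H](C(C)(C)O)C2 | intermediate
20 | garcinielliptone HC, (2R,7Z)-7-(1-hydroxy-2-methylpropylidene)-2-(2-hydroxypropan-2-yl)-5,5-bis(3-methylbut-2-en-1-yl)-2,3-dihydro-1-benzofuran-4,6(5H,7H)-dione | CC(C)=CCC1(CC=C(C)C)C(=O)C2=C(O[C@@H](C(C)(C)O)C2)/C(=C(/O)C(C)C)C1=O | target

**Step count**
Total: 8 steps. Longest linear sequence: 7 steps from phloroglucinol (steps 1, 2, 3, 5, 6, 7, 8); step 4 is a one-step side branch that prepares the chiral amine.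

**Steps most likely to fail**

Step 5. The process at risk is enantiofacial discrimination at C2 with no C3 substituent to reinforce it. Optical purity could also erode by base-mediated enolisation alpha to the ester, and the quinone methide could self-condense before the ylide reaches it. The fallback sets out from 7 and 10 and gives up asymmetric induction. Compound 10 is quaternised with DABCO to 1-(2-methoxy-2-oxoethyl)-4-aza-1-azoniabicyclo[2.2.2]octane bromide F1, whose ylide should add to 12 under the same Cs2CO3 conditions to give racemic methyl 4,6-bis(benzyloxy)-7-(2-methylpropanoyl)-2,3-dihydro-1-benzofuran-2-carboxylate F2. Preparative chromatography on a chiral stationary phase would then separate F2 into 14, where the route is rejoined, and methyl (2S)-4,6-bis(benzyloxy)-7-(2-methylpropanoyl)-2,3-dihydro-1-benzofuran-2-carboxylate F3, which DBU should epimerise back to F2 for recycling.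

Step 8. The processes at risk are O-prenylation competing with C-alkylation, arrest after the first alkylation, and solvolysis of the allylic bromide by methoxide. The fallback sets out from 17 and replaces direct prenylation by allylation and olefin metathesis. Tsuji–Trost dearomative double allylation with allyl methyl carbonate and Pd(PPh3)4 in THF should give (2R,7Z)-7-(1-hydroxy-2-methylpropylidene)-2-(2-hydroxypropan-2-yl)-5,5-di(prop-2-en-1-yl)-2,3-dihydro-1-benzofuran-4,6(5H,7H)-dione F4. Double cross-metathesis of F4 with 2-methyl-2-butene, using the second-generation Grubbs catalyst in CH2Cl2 at 40 °C, should convert both allyl groups into prenyl groups and return to the route at 20.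

Step 3. The processes at risk are attack at the ring carbon between the two benzyloxy groups, double substitution, and capture of the benzylic cation by a second arene to give a methylene-bridged dimer. The fallback sets out from 5 and uses a hydrogen-bond-directed Mannich reaction. Aqueous Me2NH and HCHO in EtOH at 60 °C should aminomethylate ortho to the free hydroxyl and give 1-[4,6-bis(benzyloxy)-3-[(dimethylamino)methyl]-2-hydroxyphenyl]-2-methylpropan-1-one F5. MeI in acetone would convert F5 into {[2,4-bis(benzyloxy)-6-hydroxy-5-(2-methylpropanoyl)phenyl]methyl}trimethylammonium iodide F6. TolSO2Na in DMF at 60 °C should then replace trimethylamine by elimination–addition through 12 and return to the route at 7.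

**Further compounds**
F1 | step 5 | 1-(2-methoxy-2-oxoethyl)-4-aza-1-azoniabicyclo[2.2.2]octane bromide | COC(=O)C[N+]12CCN(CC1)CC2.[Br-]
F2 | step 5 | racemic methyl 4,6-bis(benzyloxy)-7-(2-methylpropanoyl)-2,3-dihydro-1-benzofuran-2-carboxylate | CC(C)C(=O)c1c(OCc2ccccc2)cc(OCc2ccccc2)c2c1OC(C(=O)OC)C2
F3 | step 5 | methyl (2S)-4,6-bis(benzyloxy)-7-(2-methylpropanoyl)-2,3-dihydro-1-benzofuran-2-carboxylate | CC(C)C(=O)c1c(OCc2ccccc2)cc(OCc2ccccc2)c2c1O[C@H](C(=O)OC)C2
F4 | step 8 | (2R,7Z)-7-(1-hydroxy-2-methylpropylidene)-2-(2-hydroxypropan-2-yl)-5,5-di(prop-2-en-1-yl)-2,3-dihydro-1-benzofuran-4,6(5H,7H)-dione | C=CCC1(CC=C)C(=O)C2=C(O[C@@H](C(C)(C)O)C2)/C(=C(/O)C(C)C)C1=O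
F5 | step 3 | 1-[4,6-bis(benzyloxy)-3-[(dimethylamino)methyl]-2-hydroxyphenyl]-2-methylpropan-1-one | CC(C)C(=O)c1c(O)c(CN(C)C)c(OCc2ccccc2)cc1OCc1ccccc1
F6 | step 3 | {[2,4-bis(benzyloxy)-6-hydroxy-5-(2-methylpropanoyl)phenyl]methyl}trimethylammonium iodide | CC(C)C(=O)c1c(O)c(C[N+](C)(C)C)c(OCc2ccccc2)cc1OCc1ccccc1.[I-]
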